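The route rests on cutting ring A at C5–C6. The spiro atom C6 is the α′-carbon of a ring B cyclohexenone (C7=O) flanked by C11Me2, and C1–C5 of ring A is a five-carbon bis-electrophile. One catalytic enantioselective bromochlorination of a (Z)-allylic alcohol sets C2 and C3 in the open chain. In the key step 5,5-dimethylcyclohex-2-enone is alkylated at C6 by the C1 triflate. The re-formed enolate then closes ring A on the C5 bromide, which builds the quaternary spiro centre and relays C2/C3 to C6 through a chair. Ring B is finished by deconjugation, catalyst-controlled anti bromo-acyloxylation of C9=C10 and methylenation of C7.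

Key step: step 5

Atom labels (chamigrane numbering, used in all names of spiro compounds): ring A = C1H2, C2HBr, C3(Cl)CH3, C4H2, C5H2, spiro C6. Ring B = C6, C7 (bears exocyclic C14H2), C8H2, C9HOH, C10HBr, C11(CH3)2.

Assumption: for both chiral catalysts (steps 3 and 7) the enantiomer or pseudo-enantiomer that delivers the drawn configuration is used, and compounds 1 and 7 are bought.

Step 1
Reactants: 1 4-methyl-5,6-dihydro-2H-pyran-2-one
Product: 3 methyl (Z)-5-bromo-3-methylpent-2-enoate, via dibromoboryl ester 2 (not isolated)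
Conditions: BBr3, CH2Cl2, 0 to 23 °C; then MeOH, 0 °C
Reagents that add atoms: boron tribromide, BrB(Br)Br; methanol, CO
Why: Lewis-acid ring opening of a lactone by alkyl–oxygen cleavage, in which bromide attacks the primary O–CH2 carbon (C5) in an SN2 manner, the ring geometry (C1 cis to C4) is carried over as the (Z)-alkene, and methanolysis of the acyloxyborane gives the ester.

Step 2
Reactants: 3 methyl (Z)-5-bromo-3-methylpent-2-enoate
Product: 4 (Z)-5-bromo-3-methylpent-2-en-1-ol
Conditions: iBu2AlH (2.3 equiv), CH2Cl2, −78 °C; Rochelle salt work-up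
Reagents that add atoms: none
Why: 1,2-Reduction of a conjugated ester with iBu2AlH at low temperature leaves the primary bromide and the (Z)-geometry untouched, and the alcohol is used at once so that it cannot close to the dihydropyran.

Step 3
Reactants: 4 (Z)-5-bromo-3-methylpent-2-en-1-ol
Product: 5 (2S,3S)-2,5-dibromo-3-chloro-3-methylpentan-1-ol
Conditions: N-bromosuccinimide, ClTi(OiPr)3 (1.1 equiv), tridentate salicylaldimine ligand from 2-amino-3,3-dimethyl-1,1-diphenylbutan-1-ol (10 mol%), hexane, −20 °C
Reagents that add atoms: N-bromosuccinimide, O=C1CCC(=O)N1Br; chlorotitanium triisopropoxide, CC(C)O[Ti](Cl)(OC(C)C)OC(C)C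
Why: Titanium-bound catalytic enantioselective bromochlorination of an allylic alcohol, in which the ligand-bearing titanium alkoxide of 4 selects the alkene face for Br+ and delivers chloride anti to the tertiary, distal C3, so anti addition to the (Z)-alkene fixes the C2/C3 relative configuration and the ligand fixes the absolute (2S,3S) configuration while the primary C5–Br is inert.

Step 4
Reactants: 5 (2S,3S)-2,5-dibromo-3-chloro-3-methylpentan-1-ol
Product: 6 (2S,3S)-2,5-dibromo-3-chloro-3-methylpentyl trifluoromethanesulfonate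
Conditions: Tf2O, 2,6-lutidine, CH2Cl2, −78 °C; used cold without storage
Reagents that add atoms: trifluoromethanesulfonic anhydride, O=S(=O)(OS(=O)(=O)C(F)(F)F)C(F)(F)F
Why: Sulfonylation of the primary alcohol with a non-nucleophilic base gives the only leaving group reactive enough for a β-branched, β-bromo carbon, and no stereocentre is touched.

Step 5
Reactants: 6 (2S,3S)-2,5-dibromo-3-chloro-3-methylpentyl trifluoromethanesulfonate; 7 5,5-dimethylcyclohex-2-en-1-one
Product: 11 (2S,3S,6R)-2-bromo-3-chloro-3,11,11-trimethylspiro[5.5]undec-8-en-7-one, via lithium enolate 8 (not isolated), via monoalkylated enone 9 (not isolated), via potassium enolate 10 (not isolated)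
Conditions: 7, LiN(iPr)2 (1.05 equiv), THF, −78 °C; 6, −78 to −30 °C; then KN(SiMe3)2 (1.2 equiv), THF/DMPU, −78 to 0 °C
Reagents that add atoms: none
Why: Kinetic deprotonation of 7 gives the cross-conjugated enolate 8, whose C6 displaces the primary C1 triflate of 6 far faster than either bromide, and KN(SiMe3)2 then re-enolises 9 so that C6 attacks the C5–Br carbon from the back (SN2) and the C5–C6 bond closes ring A. The closest known reaction type is the one-pot spiroannulation of cyclic enone or vinylogous ester enolates by double α′-alkylation with a bis-electrophile. Ring A closes in the 6-(enolexo)-exo-tet mode and no other ring is formed. The only new stereocentre, spiro C6, is set by the chair-like transition state of the tether: C2–Br and C3–Cl stay equatorial (an axial C2–Br would be syn-axial to the axial C6 substituent), the bulky C11Me2 arm takes the equatorial site and the flat enolate carbon C7 the axial one, which is the target arrangement (descriptor R here only because C7=O outranks C11). The step needs triflate-before-bromide selectivity, C- over O-alkylation and six- over three-membered closure, secured respectively by the leaving-group gap, by lithium and potassium enolates in THF, and by C2 being a secondary carbon next to the quaternary C3. Any γ-dienolate formed from 9 cannot reach C5 in a small ring and drains back to 10 by proton exchange.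

Step 6
Reactants: 11 (2S,3S,6R)-2-bromo-3-chloro-3,11,11-trimethylspiro[5.5]undec-8-en-7-one
Product: 13 (2S,3S,6R)-2-bromo-3-chloro-3,11,11-trimethylspiro[5.5]undec-9-en-7-one, via lithium dienolate 12 (not isolated)
Conditions: LiN(iPr)2 (1.3 equiv), THF/DMPU, −78 °C; inverse quench into AcOH/THF, −78 °C
Reagents that add atoms: none
Why: Deconjugative protonation, in which 11 has no α′-hydrogen so the base can only remove the γ-hydrogen at C10 to give the extended dienolate 12, kinetic protonation at the α-carbon C8 moves the alkene to C9=C10, and the diequatorial ring A halides offer no antiperiplanar hydrogen for E2.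

Step 7
Reactants: 13 (2S,3S,6R)-2-bromo-3-chloro-3,11,11-trimethylspiro[5.5]undec-9-en-7-one
Product: 14 (2S,3S,6R,9S,10S)-2,10-dibromo-3-chloro-3,11,11-trimethyl-7-oxospiro[5.5]undecan-9-yl benzoate
Conditions: hydroquinidine 1,4-phthalazinediyl diether, (DHQD)2PHAL (10 mol%), PhC(O)NHBr, PhCO2H (3 equiv), toluene/CHCl3, −30 °C, dark
Reagents that add atoms: N-bromobenzamide, O=C(NBr)c1ccccc1; benzoic acid, OC(=O)c1ccccc1
Why: Catalytic asymmetric intermolecular bromoesterification of an unfunctionalised cis-alkene, in which anti opening of the bromonium ion makes C9–O and C10–Br trans, benzoate attacks C9 because C10 is neopentyl next to C11Me2, and the alkene face, which ring A differentiates only through the remote equatorial C2–Br, is chosen by the alkaloid catalyst to give (9S,10S).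

Step 8
Reactants: 14 (2S,3S,6R,9S,10S)-2,10-dibromo-3-chloro-3,11,11-trimethyl-7-oxospiro[5.5]undecan-9-yl benzoate
Product: 16 (2S,3S,6S,9S,10S)-2,10-dibromo-3-chloro-3,11,11-trimethyl-7-methylidenespiro[5.5]undecan-9-ol (CNP0247242.1), via phenylvinyl ether 15 (not isolated)
Conditions: Cp2TiMe2 (5 equiv), toluene, 70 °C, dark; then pyridinium p-toluenesulfonate (cat.), THF/H2O, 23 °C
Reagents that add atoms: dimethyltitanocene, [CH3-].[CH3-].[Ti+4].c1cc[cH-]c1.c1cc[cH-]c1
Why: Petasis methylenation, in which the non-basic Cp2Ti=CH2 formed on heating converts the hindered C7 ketone into the exocyclic alkene without eliminating the β-acyloxy group, also turns the benzoate into the 1-phenylvinyl ether 15, and mild acid hydrolysis of that enol ether frees the C9 alcohol without touching any stereocentre.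

Compound list
1 | 4-methyl-5,6-dihydro-2H-pyran-2-one | CC1=CC(=O)OCC1 | starting material
2 | dibromoboryl (Z)-5-bromo-3-methylpent-2-enoate | BrB(Br)OC(=O)/C=C(/C)CCBr | intermediate
3 | methyl (Z)-5-bromo-3-methylpent-2-enoate | COC(=O)/C=C(/C)CCBr | intermediate
4 | (Z)-5-bromo-3-methylpent-2-en-1-ol | OC/C=C(/C)CCBr | intermediate
5 | (2S,3S)-2,5-dibromo-3-chloro-3-methylpentan-1-ol | OC[C@H](Br)[C@@](C)(Cl)CCBr | intermediate
6 | (2S,3S)-2,5-dibromo-3-chloro-3-methylpentyl trifluoromethanesulfonate | FC(F)(F)S(=O)(=O)OC[C@H](Br)[C@@](C)(Cl)CCBr | intermediate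
7 | 5,5-dimethylcyclohex-2-en-1-one | O=C1C=CCC(C)(C)C1 | starting material
8 | lithium cross-conjugated (C6=C7) enolate of 7 | [Li+].[O-]C1=CC(C)(C)CC=C1 | intermediate
9 | 6-[(2S,3S)-2,5-dibromo-3-chloro-3-methylpentyl]-5,5-dimethylcyclohex-2-en-1-one (both C6 epimers) | O=C1C=CCC(C)(C)C1C[C@H](Br)[C@@](C)(Cl)CCBr | intermediate
10 | potassium cross-conjugated (C6=C7) enolate of 9 | [K+].[O-]C1=C(C[C@H](Br)[C@@](C)(Cl)CCBr)C(C)(C)CC=C1 | intermediate
11 | (2S,3S,6R)-2-bromo-3-chloro-3,11,11-trimethylspiro[5.5]undec-8-en-7-one | O=C1C=CCC(C)(C)[C@]12CC[C@](C)(Cl)[C@@H](Br)C2 | intermediate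
12 | lithium extended dienolate of 11 (O–C7=C8–C9=C10) | [Li+].[O-]C1=CC=CC(C)(C)[C@]12CC[C@](C)(Cl)[C@@H](Br)C2 | intermediate
13 | (2S,3S,6R)-2-bromo-3-chloro-3,11,11-trimethylspiro[5.5]undec-9-en-7-one | O=C1CC=CC(C)(C)[C@]12CC[C@](C)(Cl)[C@@H](Br)C2 | intermediate
14 | (2S,3S,6R,9S,10S)-2,10-dibromo-3-chloro-3,11,11-trimethyl-7-oxospiro[5.5]undecan-9-yl benzoate | O=C1C[C@H](OC(=O)c3ccccc3)[C@@H](Br)C(C)(C)[C@]12CC[C@](C)(Cl)[C@@H](Br)C2 | intermediate
15 | (2S,3S,6S,9S,10S)-2,10-dibromo-3-chloro-3,11,11-trimethyl-7-methylidene-9-(1-phenylethenyloxy)spiro[5.5]undecane | C=C1C[C@H](OC(=C)c3ccccc3)[C@@H](Br)C(C)(C)[C@]12CC[C@](C)(Cl)[C@@H](Br)C2 | intermediate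
16 | (2S,3S,6S,9S,10S)-2,10-dibromo-3-chloro-3,11,11-trimethyl-7-methylidenespiro[5.5]undecan-9-ol | C=C1C[C@H](O)[C@@H](Br)C(C)(C)[C@]12CC[C@](C)(Cl)[C@@H](Br)C2 | target

Total step count: 8. Longest linear sequence: 8 steps (1 to 16); compound 7 enters at step 5.

Steps most likely to fail

**Step 5.**
- What may go wrong:
  - The hindered C6 enolate may displace the β-branched triflate too slowly, so that elimination of triflic acid or O-alkylation takes over.
  - After the second deprotonation, three-membered closure onto C2–Br or base-induced dehydrohalogenation of the open chain may outrun six-membered closure.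
- Fallback, from 6 back to 13: a small acyclic nitrile anion replaces the cyclic enolate and ring B is built afterwards.
  - 3,3-Dimethylpent-4-enenitrile F1 is deprotonated with LiN(iPr)2 and alkylated by 6 to the open-chain nitrile F2.
  - KN(SiMe3)2 closes the same C5–C6 bond to the ring A nitrile F3, with the slim cyano group axial and the CMe2 group equatorial.
  - Allylmagnesium bromide followed by acidic hydrolysis gives the allyl ketone F4.
  - Ring-closing metathesis with the second-generation Grubbs catalyst joins C9 and C10 to give 13, which also bypasses step 6.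

**Step 7.**
- What may go wrong:
  - The catalyst may discriminate the two nearly mirror-image alkene faces poorly on this bulky substrate.
  - Its basic nitrogen may pull the alkene back into conjugation or eliminate the β-benzoate.
  - The enol may be brominated at C8.
- Fallback, from 13 back to 16: catalysis is replaced by unselective addition and an enzymatic sorting of the pseudo-enantiomeric ring B carbinols.
  - N-Bromosuccinimide in aqueous acetone gives the (9S,10S)-keto bromohydrin F5 together with the (9R,10R)-keto bromohydrin F6.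
  - Excess Cp2TiMe2 converts the pair into 16 and its (9R,10R)-diastereomer F7.
  - Candida antarctica lipase B with vinyl acetate acylates the (9R)-carbinol to the acetate F8.
  - This is the known behaviour of trans-2-bromocycloalkanols, so free 16 is separated by chromatography.

**Step 8.**
- What may go wrong:
  - Methylenation of the ketone next to the spiro centre may be too slow at a temperature the β-acyloxy ketone tolerates, so that thermal loss of benzoic acid competes.
  - The benzoate may be consumed only partly.
- Fallback, from 14 back to 16: an addition–elimination sequence replaces the titanium carbene.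
  - Me3SiCH2Li/CeCl3 at −78 °C adds to C7 to give the β-hydroxysilane F9.
  - HF·pyridine triggers the acidic Peterson elimination to the methylidene benzoate F10.
  - iBu2AlH at −78 °C removes the benzoate to give 16.

Further compounds
F1 | step 5 | 3,3-dimethylpent-4-enenitrile | C=CC(C)(C)CC#N
F2 | step 5 | 2-[(2S,3S)-2,5-dibromo-3-chloro-3-methylpentyl]-3,3-dimethylpent-4-enenitrile (both C6 epimers) | N#CC(C[C@H](Br)[C@@](C)(Cl)CCBr)C(C)(C)C=C
F3 | step 5 | (2S,3S,6R)-ring A nitrile, 2-bromo-3-chloro-3-methyl-6-(2-methylbut-3-en-2-yl)cyclohexane-6-carbonitrile (chamigrane labels) | N#C[C@]1(C(C)(C)C=C)CC[C@](C)(Cl)[C@@H](Br)C1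
F4 | step 5 | (2S,3S,6R)-allyl ketone, 1-[2-bromo-3-chloro-3-methyl-6-(2-methylbut-3-en-2-yl)cyclohexan-6-yl]but-3-en-1-one (chamigrane labels) | C=CCC(=O)[C@]1(C(C)(C)C=C)CC[C@](C)(Cl)[C@@H](Br)C1
F5 | step 7 | (2S,3S,6R,9S,10S)-2,10-dibromo-3-chloro-9-hydroxy-3,11,11-trimethylspiro[5.5]undecan-7-one | O=C1C[C@H](O)[C@@H](Br)C(C)(C)[C@]12CC[C@](C)(Cl)[C@@H](Br)C2
F6 | step 7 | (2S,3S,6R,9R,10R)-2,10-dibromo-3-chloro-9-hydroxy-3,11,11-trimethylspiro[5.5]undecan-7-one | O=C1C[C@@H](O)[C@H](Br)C(C)(C)[C@]12CC[C@](C)(Cl)[C@@H](Br)C2
F7 | step 7 | (2S,3S,6S,9R,10R)-2,10-dibromo-3-chloro-3,11,11-trimethyl-7-methylidenespiro[5.5]undecan-9-ol | C=C1C[C@@H](O)[C@H](Br)C(C)(C)[C@]12CC[C@](C)(Cl)[C@@H](Br)C2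
F8 | step 7 | (2S,3S,6S,9R,10R)-2,10-dibromo-3-chloro-3,11,11-trimethyl-7-methylidenespiro[5.5]undecan-9-yl acetate | C=C1C[C@@H](OC(C)=O)[C@H](Br)C(C)(C)[C@]12CC[C@](C)(Cl)[C@@H](Br)C2
F9 | step 8 | (2S,3S,9S,10S)-2,10-dibromo-3-chloro-7-hydroxy-3,11,11-trimethyl-7-(trimethylsilylmethyl)spiro[5.5]undecan-9-yl benzoate (C6 as in 14, C7 unassigned) | C[Si](C)(C)CC1(O)C[C@H](OC(=O)c3ccccc3)[C@@H](Br)C(C)(C)[C@]12CC[C@](C)(Cl)[C@@H](Br)C2
F10 | step 8 | (2S,3S,6S,9S,10S)-2,10-dibromo-3-chloro-3,11,11-trimethyl-7-methylidenespiro[5.5]undecan-9-yl benzoate | C=C1C[C@H](OC(=O)c3ccccc3)[C@@H](Br)C(C)(C)[C@]12CC[C@](C)(Cl)[C@@H](Br)C2
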